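**Numbering used throughout.** Ring atoms of the target are numbered as in 1‑aryl‑1,2‑dihydronaphthalene: C1 (aryl‑bearing), C2, C3, C4, C4a, C5–C8, C8a. Compounds 1–18 are defined in the steps and the list below. BHA = 2,6‑di‑tert‑butyl‑4‑methoxyphenyl; TIPS = triisopropylsilyl.

## The problem

Target 18 is a (1R,2S)-1‑aryl‑1,2‑dihydronaphthalene. Ring A (C1–C2–C3=C4–C4a–C8a) is fused to a benzo ring B that carries OMe at C6, C7 and C8. C1 is a diaryl methine that sits peri to the C8 methoxy group and carries the 3,4‑dimethoxyphenyl ring. C2 carries CH2OH trans to that aryl group, and C3 carries CH2OH on the styrenic C3=C4 bond. A synthesis has to decide which of two similar methoxyarenes becomes the fused ring, and it has to make the aryl–C1 bond next to a flanking methoxy group. The two contiguous stereocentres have no third centre to lean on, so absolute configuration must come from a reagent or an auxiliary. C2 is epimerizable while its carbon is at the carboxyl level, so C1 can control C2 thermodynamically, but not the reverse. The C3=C4 bond must stay where it is: migration towards C1/C2 or dehydrogenation to the 1‑arylnaphthalene erases both stereocentres. The electron‑rich rings, the doubly benzylic C1–H and the allylic/benzylic alcohols rule out oxidants and strong acid late in the route.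

**Structural feature that the plan exploits.** Ring A of 18 is a naphthalene ring that has taken up Ar–H across C1=C2: C1 and C2 are sp3, while C3=C4 is still conjugated to the intact ring B. The carbon on C2 can be raised to a carboxyl, which makes C1 the β‑carbon of an arene‑embedded enoate. The carbon on C3 can be kept as a non‑conjugating CH2O group, so C4 is not activated.

## Retrosynthesis

**18 ⇒ 17 ⇒ 16 (C–O/oxidation‑level changes only).** The C2 hydroxymethyl of 18 is traced to a hindered aryl ester in 16, and the C3 hydroxymethyl to its silyl ether (17 is the mono‑protected diol). The ester level at C2 is what makes C1 electrophilic in the precursor and C2 epimerizable in the product. The forward steps are a hydride reduction and a fluoride deprotection that touch no stereocentre.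

**16 ⇒ 11 + 12 (key cut: C1–aryl bond and C2–H bond).** Removing the aryl group from C1 and the hydrogen from C2 returns ring A to a flat naphthalene, 11, and the aryl group to bromide 12 (as aryllithium 13). The neighbouring ring‑forming cuts (C1–C8a or C4–C4a) close ring A at the same moment as the stereocentres are made. Here ring A already exists, and the stereogenic event is a single intermolecular addition. Precursor 11 is achiral, has no stereocentre and already holds every carbon of the bicyclic core. The forward reaction must add the aryl group 1,4 (not 1,2) to the ester, at C1 only, on one face, and the C2 ester must end up trans.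

**11 ⇒ 10 ⇒ 9 ⇒ 5 + 6 (differentiation of the two carboxyl carbons).** 11 needs an activating, carbonyl‑shielded ester on C2 and an inert CH2OSi group on C3. This is reached from half‑ester 5, whose free acid on C2 is esterified with phenol 6 (to 9) and whose methyl ester on C3 is then reduced (10) and silylated (11). The forward steps need only chemoselectivity between a methyl ester and a shielded aryl ester.

**5 ⇒ 2 + 3 (cut of C1–C8a and C3=C4).** Ring A of the naphthalene is taken apart into bromoaldehyde 2 and 4‑methyl itaconate 3. The aldehyde carbon of 2 becomes C4 and the C–Br carbon becomes C8a. Compound 3 supplies C1, C2, C3 and both carboxyl carbons, already differentiated as acid and ester. A phthalaldehyde/succinate condensation would give the same ring but with two identical esters. Here the position of bromine in 2 decides that the free acid ends on C2, next to the C1 that is peri to C8‑OMe.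

**2 ⇒ 1 (C–Br).** Bromination of 3,4,5‑trimethoxybenzaldehyde 1 at one of its two equivalent free positions.

## Roads not taken

**Alternative 1: cut C1–C8a (the most obvious route).** Two Stobbe condensations of dimethyl succinate with veratraldehyde and 3,4,5‑trimethoxybenzaldehyde give the dibenzylidenesuccinate A1. Acid‑mediated cyclization closes ring A to the racemic trans diester A2, and hydride reduction gives the racemic diol. The route is short, but the ring closure that creates C1 is an achiral cationic/electrocyclic event. Absolute control would need an attached auxiliary or a resolution. Which arene acts as nucleophile rests only on a small electronic difference between two methoxyarenes. In the chosen plan regiochemistry is fixed by connectivity and the face of C1 by a reagent.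

**Alternative 2: set C1 first on an open chain, then cut C4–C4a.** Rh‑catalysed asymmetric conjugate addition of 3,4‑dimethoxyphenylboronic acid to tert‑butyl 2,3,4‑trimethoxycinnamate would give the diarylpropanoate A3. Enolate alkylation, chain extension, Friedel–Crafts closure onto the ring and elimination would then have to build C2, C3, C4 and the C3=C4 bond. C1 is made catalytically, but ring A and the alkene still cost five or more steps. In those steps C2 is set only by acyclic 1,2‑induction, and the alkene position must be fixed by elimination next to an epimerizable centre. The chosen key step makes the C1–aryl bond and both stereocentres at once and inherits the alkene from the arene.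

**Alternative 3: biomimetic anodic 8–8′ coupling (cut C2–C3 and C1–C8a together).** Anodic cross‑coupling of methyl sinapate with methyl ferulate would give a bis‑quinone methide that cyclizes to the phenolic dihydronaphthalene diester A4. O‑Methylation to A2 and reduction would follow. This is the shortest route on paper. Three selections are uncontrolled: homo‑ versus cross‑coupling, C–C versus C–O coupling, and which ring attacks which quinone methide. The product is also racemic.

Key step: step 6

**Assumption.** The (S,S)‑diether ligand is written in step 6. Which antipode delivers (1R) on this 3‑substituted ester must be read from the first run, and the equally available (R,R)‑ligand is used instead if the sense is opposite.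

## Route

Step 1
Reactants: 1 3,4,5‑trimethoxybenzaldehyde
Product: 2 2‑bromo‑3,4,5‑trimethoxybenzaldehyde
Conditions: NBS (1.05 equiv), CHCl3, reflux
Reagents that add atoms: N‑bromosuccinimide O=C1CCC(=O)N1Br
Why: Electrophilic aromatic bromination; the two free positions of 1 are equivalent and activated by ortho/para methoxy groups, and the bromine lands on the carbon that becomes C8a, next to the future C8‑OMe.

Step 2
Reactants: 2 2‑bromo‑3,4,5‑trimethoxybenzaldehyde; 3 4‑methyl itaconate (4‑methoxy‑2‑methylidene‑4‑oxobutanoic acid, 1.5 equiv)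
Product: 5 3‑(methoxycarbonyl)‑6,7,8‑trimethoxynaphthalene‑2‑carboxylic acid, via Heck adduct 4 (not isolated)
Conditions: Pd(OAc)2 (5 mol %), P(o‑tol)3 (10 mol %), K2CO3 (3 equiv), DMF, 100 °C; aq. HCl work‑up
Reagents that add atoms: none
Why: Domino Mizoroki–Heck/intramolecular aldol (Knoevenagel‑type) condensation: aryl‑Pd adds to the CH2= terminus of 3 (future C1), the ester‑activated CH2 of 4 closes onto the ortho aldehyde (C3–C4, 6‑exo‑trig), and loss of water aromatizes. The connectivity of 3 places the free acid on C2 and the methyl ester on C3, and both alkene isomers of 4 converge through the common dienolate.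

Step 3
Reactants: 5 3‑(methoxycarbonyl)‑6,7,8‑trimethoxynaphthalene‑2‑carboxylic acid; 6 2,6‑di‑tert‑butyl‑4‑methoxyphenol
Product: 9 2‑(2,6‑di‑tert‑butyl‑4‑methoxyphenyl) 3‑methyl 6,7,8‑trimethoxynaphthalene‑2,3‑dicarboxylate, via acid chloride 7 (not isolated), via lithium aryloxide 8 (not isolated)
Conditions: 5, (COCl)2, cat. DMF, CH2Cl2, 0 °C, evaporate; 6, n‑BuLi, THF, 0 °C; combine, −20 °C → rt
Reagents that add atoms: none
Why: Acid chloride formation and O‑acylation of a hindered lithium phenoxide, the standard entry to BHA esters; low temperature keeps the half‑ester chloride from exchanging with its regioisomer through the cyclic pseudo‑chloride. The aryl ester is orthogonal to the methyl ester in step 4 and shields the carbonyl in step 6.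

Step 4
Reactants: 9 2‑(2,6‑di‑tert‑butyl‑4‑methoxyphenyl) 3‑methyl 6,7,8‑trimethoxynaphthalene‑2,3‑dicarboxylate
Product: 10 2,6‑di‑tert‑butyl‑4‑methoxyphenyl 3‑(hydroxymethyl)‑6,7,8‑trimethoxynaphthalene‑2‑carboxylate
Conditions: DIBAL‑H (2.5 equiv), CH2Cl2, −78 → 0 °C; aq. potassium sodium tartrate
Reagents that add atoms: none
Why: Chemoselective hydride reduction: the methyl ester goes to the primary alcohol, while the BHA ester, whose carbonyl faces are covered by the two tert‑butyl groups, is inert at low temperature; the buffered work‑up avoids lactonization.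

Step 5
Reactants: 10 2,6‑di‑tert‑butyl‑4‑methoxyphenyl 3‑(hydroxymethyl)‑6,7,8‑trimethoxynaphthalene‑2‑carboxylate
Product: 11 2,6‑di‑tert‑butyl‑4‑methoxyphenyl 6,7,8‑trimethoxy‑3‑{[(triisopropylsilyl)oxy]methyl}naphthalene‑2‑carboxylate
Conditions: TIPSCl, imidazole, DMF, 0 °C → rt
Reagents that add atoms: chlorotriisopropylsilane CC(C)[Si](Cl)(C(C)C)C(C)C
Why: Standard silylation of a primary benzylic alcohol; the bulky, poorly coordinating TIPS ether removes the acidic OH, does not guide a lithium base to the benzylic CH2, and survives steps 6 and 7.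

Step 6
Reactants: 11 2,6‑di‑tert‑butyl‑4‑methoxyphenyl 6,7,8‑trimethoxy‑3‑{[(triisopropylsilyl)oxy]methyl}naphthalene‑2‑carboxylate; 12 4‑bromo‑1,2‑dimethoxybenzene
Product: 16 2,6‑di‑tert‑butyl‑4‑methoxyphenyl (1R,2S)‑1‑(3,4‑dimethoxyphenyl)‑6,7,8‑trimethoxy‑3‑{[(triisopropylsilyl)oxy]methyl}‑1,2‑dihydronaphthalene‑2‑carboxylate, via aryllithium 13 (not isolated), via lithium enolate 14 (not isolated), via cis ester 15 (not isolated)
Conditions: 12, t‑BuLi (2 equiv per 12), Et2O, −78 °C; (S,S)‑1,2‑dimethoxy‑1,2‑diphenylethane, 11, toluene, −78 → −45 °C, Ar; t‑BuOH, −78 °C; then t‑BuOK (cat.), THF, 0 °C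
Reagents that add atoms: none
Why: Br/Li exchange gives aryllithium 13, whose chelate with the C2‑symmetric diether binds the ester carbonyl of 11 and transfers the aryl group to C1 through a six‑membered Li–O=C–C2=C1 array; this 1,4‑addition dearomatizes ring A only, leaves ring B and the C3=C4 styrene intact, and gives enolate 14. The closest known reaction type is the chiral‑diether‑mediated conjugate addition of aryllithiums to BHA naphthoates (with oxazoline‑directed naphthalene dearomatization as its covalent‑auxiliary counterpart). No ring is closed: ring A changes from arene to 1,2‑dihydroarene. C1 is set by reagent control, since 11 is flat and achiral and the lithium carrying the stereogenic O‑methyl groups of the ligand selects one face. C2 is set by substrate control under thermodynamic conditions: protonation of 14 anti to the new aryl group should give cis ester 15, which catalytic t‑BuOK equilibrates through the enolate to trans ester 16. In 16 the C1 aryl group is pushed pseudoaxial by the peri C8‑OMe and the C2 ester is pushed pseudoaxial by A(1,2) strain with the C3 substituent, and only the trans isomer allows both to be axial. The step needs 1,4 over 1,2 addition (secured by the tert‑butyl shielding of the carbonyl), C1 over C4 (only C1 is β to a carbonyl, the CH2OTIPS group does not conjugate) and addition over benzylic deprotonation (an aryllithium in toluene is a poor base and the bulky silyl ether does not direct it). Air is excluded because the enolate would oxidize to the 1‑arylnaphthalene.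

Step 7
Reactants: 16 2,6‑di‑tert‑butyl‑4‑methoxyphenyl (1R,2S)‑1‑(3,4‑dimethoxyphenyl)‑6,7,8‑trimethoxy‑3‑{[(triisopropylsilyl)oxy]methyl}‑1,2‑dihydronaphthalene‑2‑carboxylate
Product: 17 [(1R,2S)‑1‑(3,4‑dimethoxyphenyl)‑6,7,8‑trimethoxy‑3‑{[(triisopropylsilyl)oxy]methyl}‑1,2‑dihydronaphthalen‑2‑yl]methanol
Conditions: LiAlH4, THF, 0 °C → reflux; aq. NaOH work‑up
Reagents that add atoms: none
Why: LiAlH4 reduction of the hindered aryl ester to the primary alcohol with release of the phenol; the styrenic alkene, silyl ether and aryl ethers are inert to hydride, and C2 is no longer epimerizable once reduced.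

Step 8
Reactants: 17 [(1R,2S)‑1‑(3,4‑dimethoxyphenyl)‑6,7,8‑trimethoxy‑3‑{[(triisopropylsilyl)oxy]methyl}‑1,2‑dihydronaphthalen‑2‑yl]methanol
Product: 18 [(1R,2S)‑1‑(3,4‑dimethoxyphenyl)‑3‑(hydroxymethyl)‑6,7,8‑trimethoxy‑1,2‑dihydronaphthalen‑2‑yl]methanol
Conditions: TBAF, THF, 0 °C → rt
Reagents that add atoms: none
Why: Fluoride desilylation under non‑acidic, non‑oxidizing conditions; the acid‑sensitive allylic/benzylic diol and the dihydronaphthalene are left alone and no stereocentre is touched.

## Compound list

1 | 3,4,5‑trimethoxybenzaldehyde | COc1cc(C=O)cc(OC)c1OC | starting material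
2 | 2‑bromo‑3,4,5‑trimethoxybenzaldehyde | COc1cc(C=O)c(Br)c(OC)c1OC | intermediate
3 | 4‑methyl itaconate (4‑methoxy‑2‑methylidene‑4‑oxobutanoic acid) | COC(=O)CC(=C)C(=O)O | starting material
4 | (2E)‑2‑[(2‑formyl‑4,5,6‑trimethoxyphenyl)methylidene]‑4‑methoxy‑4‑oxobutanoic acid (Heck adduct) | OC(=O)/C(CC(=O)OC)=C/c1c(C=O)cc(OC)c(OC)c1OC | intermediate (not isolated)
5 | 3‑(methoxycarbonyl)‑6,7,8‑trimethoxynaphthalene‑2‑carboxylic acid | COC(=O)c1cc2cc(OC)c(OC)c(OC)c2cc1C(=O)O | intermediate
6 | 2,6‑di‑tert‑butyl‑4‑methoxyphenol | COc1cc(C(C)(C)C)c(O)c(C(C)(C)C)c1 | starting material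
7 | 3‑(methoxycarbonyl)‑6,7,8‑trimethoxynaphthalene‑2‑carbonyl chloride | COC(=O)c1cc2cc(OC)c(OC)c(OC)c2cc1C(Cl)=O | intermediate (not isolated)
8 | lithium 2,6‑di‑tert‑butyl‑4‑methoxyphenoxide | COc1cc(C(C)(C)C)c(O[Li])c(C(C)(C)C)c1 | intermediate (not isolated)
9 | 2‑(2,6‑di‑tert‑butyl‑4‑methoxyphenyl) 3‑methyl 6,7,8‑trimethoxynaphthalene‑2,3‑dicarboxylate | COC(=O)c1cc2cc(OC)c(OC)c(OC)c2cc1C(=O)Oc1c(C(C)(C)C)cc(OC)cc1C(C)(C)C | intermediate
10 | 2,6‑di‑tert‑butyl‑4‑methoxyphenyl 3‑(hydroxymethyl)‑6,7,8‑trimethoxynaphthalene‑2‑carboxylate | COc1cc(C(C)(C)C)c(OC(=O)c2cc3c(OC)c(OC)c(OC)cc3cc2CO)c(C(C)(C)C)c1 | intermediate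
11 | 2,6‑di‑tert‑butyl‑4‑methoxyphenyl 6,7,8‑trimethoxy‑3‑{[(triisopropylsilyl)oxy]methyl}naphthalene‑2‑carboxylate | COc1cc(C(C)(C)C)c(OC(=O)c2cc3c(OC)c(OC)c(OC)cc3cc2CO[Si](C(C)C)(C(C)C)C(C)C)c(C(C)(C)C)c1 | intermediate (key‑step precursor)
12 | 4‑bromo‑1,2‑dimethoxybenzene | COc1ccc(Br)cc1OC | starting material
13 | 3,4‑dimethoxyphenyllithium | COc1ccc([Li])cc1OC | intermediate (not isolated)
14 | lithium enolate of 16, (1R), C2 trigonal | COc1ccc([C@@H]2c3c(cc(OC)c(OC)c3OC)C=C(CO[Si](C(C)C)(C(C)C)C(C)C)C2=C(O[Li])Oc2c(C(C)(C)C)cc(OC)cc2C(C)(C)C)cc1OC | intermediate (not isolated)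
15 | 2,6‑di‑tert‑butyl‑4‑methoxyphenyl (1R,2R)‑1‑(3,4‑dimethoxyphenyl)‑6,7,8‑trimethoxy‑3‑{[(triisopropylsilyl)oxy]methyl}‑1,2‑dihydronaphthalene‑2‑carboxylate (cis) | COc1ccc([C@@H]2c3c(cc(OC)c(OC)c3OC)C=C(CO[Si](C(C)C)(C(C)C)C(C)C)[C@@H]2C(=O)Oc2c(C(C)(C)C)cc(OC)cc2C(C)(C)C)cc1OC | intermediate (not isolated)
16 | 2,6‑di‑tert‑butyl‑4‑methoxyphenyl (1R,2S)‑1‑(3,4‑dimethoxyphenyl)‑6,7,8‑trimethoxy‑3‑{[(triisopropylsilyl)oxy]methyl}‑1,2‑dihydronaphthalene‑2‑carboxylate (trans) | COc1ccc([C@@H]2c3c(cc(OC)c(OC)c3OC)C=C(CO[Si](C(C)C)(C(C)C)C(C)C)[C@H]2C(=O)Oc2c(C(C)(C)C)cc(OC)cc2C(C)(C)C)cc1OC | intermediate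
17 | [(1R,2S)‑1‑(3,4‑dimethoxyphenyl)‑6,7,8‑trimethoxy‑3‑{[(triisopropylsilyl)oxy]methyl}‑1,2‑dihydronaphthalen‑2‑yl]methanol | COc1ccc([C@@H]2c3c(cc(OC)c(OC)c3OC)C=C(CO[Si](C(C)C)(C(C)C)C(C)C)[C@H]2CO)cc1OC | intermediate
18 | [(1R,2S)‑1‑(3,4‑dimethoxyphenyl)‑3‑(hydroxymethyl)‑6,7,8‑trimethoxy‑1,2‑dihydronaphthalen‑2‑yl]methanol | COc1ccc([C@@H]2c3c(cc(OC)c(OC)c3OC)C=C(CO)[C@H]2CO)cc1OC | target

## Step count and least certain steps

Total steps: 8. Longest linear sequence: 8 (1 → 18).

**Step 6 (key step).** Three things may go wrong.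
- Addition may be slow or unselective. The three methoxy groups lower the electrophilicity of C1, and the ester is twisted by the flanking CH2OTIPS group. Benzylic lithiation at C3–CH2O, followed by silyl migration, could then compete.
- Facial discrimination may be poor, because the C8‑OMe and the silyloxy oxygen compete with the diether for lithium.
- During equilibration the double bond may migrate into conjugation with the ester, or traces of air may aromatize the enolate.

Fallback (covalent auxiliary, known chemistry), setting out from 5 and returning at 17. Acid 5 is converted through chloride 7 with (R)‑tert‑leucinol into the hydroxy amide F1. F1 is cyclized (MsCl, Et3N) to the (4R)‑oxazoline ester F2. LiBH4 reduces the methyl ester to the hydroxymethyl oxazoline F3, and silylation gives the TIPS ether F4. Aryllithium 13 then adds to C1 of F4 by nitrogen‑directed delivery anti to the tert‑butyl group (oxazoline‑directed dearomatizing addition). Proton quench and base equilibration give the trans dihydronaphthalene oxazoline F5. N‑Methylation (MeOTf) to the oxazolinium triflate F6, borohydride reduction to the oxazolidine F7 and mild aqueous acid release the aldehyde F8. NaBH4 reduces F8 to 17. On the steric model the (4R)‑auxiliary is the one required for (1R); its antipode is used if the model proves wrong.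

**Step 2.** Base may isomerize the itaconate to unreactive mesaconate/citraconate‑type alkenes. Oxidative addition at the doubly ortho‑substituted bromide may be slow, or the ring closure of 4 may be incomplete in the presence of the free carboxylate.

Fallback, setting out from 2 and 3 and returning at 5. Compound 3 is esterified (tert‑butyl trichloroacetimidate) to 1‑tert‑butyl 4‑methyl itaconate F9. Heck coupling with 2 under amine base gives the isolated benzylidenesuccinate F10. A separate DBU step closes and aromatizes the ring to the mixed diester F11, and TFA cleaves the tert‑butyl ester to 5.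

**Step 3.** The half‑ester chloride 7 may exchange acyl positions with its neighbouring ester through a cyclic pseudo‑chloride, or collapse to the anhydride, while the slow acylation of the hindered phenoxide proceeds. Either event would scramble the C2/C3 differentiation.

Fallback, setting out from 5 and returning at 11. LiBH4 reduces the methyl ester of the lithium salt of 5, and acid work‑up closes the lactone F12, which locks the regiochemistry. Saponification and double silylation give the silyl ester silyl ether F13. Carbonate methanolysis cleaves only the silyl ester to the acid F14. Neutral chlorination (1‑chloro‑N,N,2‑trimethylpropenylamine) gives the acid chloride F15, which has no neighbouring ester to exchange with. Acylation of aryloxide 8 with F15 gives 11.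

**Step 7.** Hydride may act as a base on the acidic C2–H of the shielded ester (enolization instead of reduction), or reduction may be incomplete even at reflux.

Fallback: the oxazoline series described under step 6 (from 5 through F1–F8 to 17) also answers this step. There the C2 carbon is released as aldehyde F8 and reduced with NaBH4, without passing through a shielded ester. It makes no further compound (entry F0).

## Further compounds

F1 | step 6 | methyl 3‑{[(2R)‑1‑hydroxy‑3,3‑dimethylbutan‑2‑yl]carbamoyl}‑5,6,7‑trimethoxynaphthalene‑2‑carboxylate | COC(=O)c1cc2cc(OC)c(OC)c(OC)c2cc1C(=O)N[C@@H](CO)C(C)(C)C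
F2 | step 6 | methyl 3‑[(4R)‑4‑tert‑butyl‑4,5‑dihydro‑1,3‑oxazol‑2‑yl]‑5,6,7‑trimethoxynaphthalene‑2‑carboxylate | COC(=O)c1cc2cc(OC)c(OC)c(OC)c2cc1C1=N[C@@H](CO1)C(C)(C)C
F3 | step 6 | {3‑[(4R)‑4‑tert‑butyl‑4,5‑dihydro‑1,3‑oxazol‑2‑yl]‑5,6,7‑trimethoxynaphthalen‑2‑yl}methanol | OCc1cc2cc(OC)c(OC)c(OC)c2cc1C1=N[C@@H](CO1)C(C)(C)C
F4 | step 6 | (4R)‑4‑tert‑butyl‑2‑(6,7,8‑trimethoxy‑3‑{[(triisopropylsilyl)oxy]methyl}naphthalen‑2‑yl)‑4,5‑dihydro‑1,3‑oxazole | CC(C)[Si](OCc1cc2cc(OC)c(OC)c(OC)c2cc1C1=N[C@@H](CO1)C(C)(C)C)(C(C)C)C(C)C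
F5 | step 6 | (4R)‑4‑tert‑butyl‑2‑[(1R,2S)‑1‑(3,4‑dimethoxyphenyl)‑6,7,8‑trimethoxy‑3‑{[(triisopropylsilyl)oxy]methyl}‑1,2‑dihydronaphthalen‑2‑yl]‑4,5‑dihydro‑1,3‑oxazole | COc1ccc([C@@H]2c3c(cc(OC)c(OC)c3OC)C=C(CO[Si](C(C)C)(C(C)C)C(C)C)[C@H]2C2=N[C@@H](CO2)C(C)(C)C)cc1OC
F6 | step 6 | N‑methyloxazolinium trifluoromethanesulfonate of F5 | COc1ccc([C@@H]2c3c(cc(OC)c(OC)c3OC)C=C(CO[Si](C(C)C)(C(C)C)C(C)C)[C@H]2C2=[N+](C)[C@@H](CO2)C(C)(C)C)cc1OC.[O-]S(=O)(=O)C(F)(F)F
F7 | step 6 | (4R)‑4‑tert‑butyl‑3‑methyl‑2‑[(1R,2S)‑1‑(3,4‑dimethoxyphenyl)‑6,7,8‑trimethoxy‑3‑{[(triisopropylsilyl)oxy]methyl}‑1,2‑dihydronaphthalen‑2‑yl]‑1,3‑oxazolidine (aminal carbon undefined) | COc1ccc([C@@H]2c3c(cc(OC)c(OC)c3OC)C=C(CO[Si](C(C)C)(C(C)C)C(C)C)[C@H]2C2N(C)[C@@H](CO2)C(C)(C)C)cc1OC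
F8 | step 6 | (1R,2S)‑1‑(3,4‑dimethoxyphenyl)‑6,7,8‑trimethoxy‑3‑{[(triisopropylsilyl)oxy]methyl}‑1,2‑dihydronaphthalene‑2‑carbaldehyde | COc1ccc([C@@H]2c3c(cc(OC)c(OC)c3OC)C=C(CO[Si](C(C)C)(C(C)C)C(C)C)[C@H]2C=O)cc1OC
F9 | step 2 | 1‑tert‑butyl 4‑methyl 2‑methylidenebutanedioate | COC(=O)CC(=C)C(=O)OC(C)(C)C
F10 | step 2 | 1‑tert‑butyl 4‑methyl (2E)‑2‑[(2‑formyl‑4,5,6‑trimethoxyphenyl)methylidene]butanedioate | COC(=O)C/C(C(=O)OC(C)(C)C)=C\c1c(C=O)cc(OC)c(OC)c1OC
F11 | step 2 | 2‑tert‑butyl 3‑methyl 6,7,8‑trimethoxynaphthalene‑2,3‑dicarboxylate | COC(=O)c1cc2cc(OC)c(OC)c(OC)c2cc1C(=O)OC(C)(C)C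
F12 | step 3 | 6,7,8‑trimethoxynaphtho[2,3‑c]furan‑1(3H)‑one | COc1cc2cc3COC(=O)c3cc2c(OC)c1OC
F13 | step 3 | triisopropylsilyl 6,7,8‑trimethoxy‑3‑{[(triisopropylsilyl)oxy]methyl}naphthalene‑2‑carboxylate | COc1cc2cc(CO[Si](C(C)C)(C(C)C)C(C)C)c(C(=O)O[Si](C(C)C)(C(C)C)C(C)C)cc2c(OC)c1OC
F14 | step 3 | 6,7,8‑trimethoxy‑3‑{[(triisopropylsilyl)oxy]methyl}naphthalene‑2‑carboxylic acid | COc1cc2cc(CO[Si](C(C)C)(C(C)C)C(C)C)c(C(=O)O)cc2c(OC)c1OC
F15 | step 3 | 6,7,8‑trimethoxy‑3‑{[(triisopropylsilyl)oxy]methyl}naphthalene‑2‑carbonyl chloride | COc1cc2cc(CO[Si](C(C)C)(C(C)C)C(C)C)c(C(Cl)=O)cc2c(OC)c1OC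
F0 | step 7 | none | none
A1 | alternative 1 | dimethyl (2E,3E)‑2‑(3,4‑dimethoxybenzylidene)‑3‑(3,4,5‑trimethoxybenzylidene)butanedioate | COC(=O)/C(=C/c1ccc(OC)c(OC)c1)C(=C/c1cc(OC)c(OC)c(OC)c1)\C(=O)OC
A2 | alternative 1 | rac‑dimethyl trans‑1‑(3,4‑dimethoxyphenyl)‑6,7,8‑trimethoxy‑1,2‑dihydronaphthalene‑2,3‑dicarboxylate (one enantiomer drawn) | COc1ccc([C@@H]2c3c(cc(OC)c(OC)c3OC)C=C(C(=O)OC)[C@H]2C(=O)OC)cc1OC
A3 | alternative 2 | tert‑butyl (3R)‑3‑(3,4‑dimethoxyphenyl)‑3‑(2,3,4‑trimethoxyphenyl)propanoate | COc1ccc([C@@H](CC(=O)OC(C)(C)C)c2ccc(OC)c(OC)c2OC)cc1OC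
A4 | alternative 3 | rac‑dimethyl trans‑7‑hydroxy‑1‑(4‑hydroxy‑3‑methoxyphenyl)‑6,8‑dimethoxy‑1,2‑dihydronaphthalene‑2,3‑dicarboxylate (one enantiomer drawn) | COc1cc([C@@H]2c3c(cc(OC)c(O)c3OC)C=C(C(=O)OC)[C@H]2C(=O)OC)ccc1O
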